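**Strategy.** Cutting the four ester bonds leaves an orsellinic acid (ring A), two (R)-3-oxybutanoate units (B1, B2) and twice the same (R)-1-arylpropan-2-ol, since ring C is ring D plus one carboxyl carbon. The key step exploits the pattern of ring D: oxygen on C1 and C3, hydrogen on C2, C4 and C6, the (R)-2-oxypropyl chain on C5. Heating a 3-alkylcyclobutenone that already holds the silylated carbinol with a C-silylated siloxyalkyne forms bonds C1–C2, C3–C4 and C1–C6 and closes the benzene ring in one operation, the 1,3,5 pattern being fixed by mechanism. Formylation and oxidation of the same arene later give ring C.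

Key step: step 6

Assumption: all four stereocentres of the target SMILES are read as R. The two chain carbinols come from (R)-propylene oxide, and the two butanoate centres come from Mitsunobu inversion of an (S)-alcohol.
Remark: alcohol 19 is made once and divided. One portion becomes ring C (step 13) and the other becomes ring D (step 18).

**Step 1**
Reactants: 1 (R)-propylene oxide; 2 lithium acetylide–ethylenediamine complex
Product: 3 (R)-pent-4-yn-2-ol
Conditions: DMSO, 0 °C → rt; then H2O
Reagents that add atoms: none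
Why: SN2 opening of a terminal epoxide by an acetylide takes place at the unsubstituted CH2 carbon, so the C–O bond of the stereocentre is never touched and the R configuration of 1 is carried into 3.

**Step 2**
Reactants: 3 (R)-pent-4-yn-2-ol
Product: 4 (R)-tert-butyldimethyl(pent-4-yn-2-yloxy)silane
Conditions: TBSCl, imidazole, CH2Cl2, rt
Reagents that add atoms: tert-butyldimethylsilyl chloride, CC(C)(C)[Si](C)(C)Cl
Why: Imidazole-promoted silylation of a secondary alcohol masks the hydroxyl, which 5 would otherwise acylate in the next step, and leaves the stereocentre alone.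

**Step 3**
Reactants: 4 (R)-tert-butyldimethyl(pent-4-yn-2-yloxy)silane; 5 trichloroacetyl chloride
Product: 7 (R)-3-[2-(tert-butyldimethylsilyloxy)propyl]-4,4-dichlorocyclobut-2-en-1-one, via dichloroketene 6 (not isolated)
Conditions: Zn–Cu couple, Et2O–DME, slow addition of 5, rt → reflux
Reagents that add atoms: none
Why: In this ketene–alkyne [2+2] cycloaddition the terminal alkyne carbon attacks the carbonyl carbon of dichloroketene (made by zinc dechlorination of 5), which places the chain on C3 next to the CCl2 group, while DME ties up ZnCl2 and so spares the silyl ether.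

**Step 4**
Reactants: 7 (R)-3-[2-(tert-butyldimethylsilyloxy)propyl]-4,4-dichlorocyclobut-2-en-1-one
Product: 8 (R)-3-[2-(tert-butyldimethylsilyloxy)propyl]cyclobut-2-en-1-one
Conditions: Zn dust, AcOH, TMEDA, EtOH, 0 °C → rt
Reagents that add atoms: none
Why: Reductive dechlorination of an α,α-dichloroketone by zinc in TMEDA-buffered acetic acid removes both chlorines (also from any allylically shifted 2,4-dichloro isomer) under conditions mild enough for the strained enone and the silyl ether.

**Step 5**
Reactants: 9 ethynyltrimethylsilane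
Product: 12 1-(triisopropylsilyloxy)-2-(trimethylsilyl)ethyne, via lithium acetylide 10 (not isolated), via lithium ynolate 11 (not isolated)
Conditions: n-BuLi, THF, −78 °C; LiOOt-Bu (from anhydrous t-BuOOH and LiN(SiMe3)2, THF, −78 °C), −78 → 0 °C; TIPSOTf, −78 → 0 °C
Reagents that add atoms: tert-butyl hydroperoxide, CC(C)(C)OO; triisopropylsilyl triflate, CC(C)[Si](OS(=O)(=O)C(F)(F)F)(C(C)C)C(C)C
Why: Oxidation of a lithium acetylide by lithium tert-butyl peroxide (displacement on the O–O bond) is an established entry to lithium ynolates, and the hard, bulky silyl triflate captures the silyl-substituted ynolate on oxygen, where small chlorosilanes would silylate carbon.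

**Step 6**
Reactants: 8 (R)-3-[2-(tert-butyldimethylsilyloxy)propyl]cyclobut-2-en-1-one; 12 1-(triisopropylsilyloxy)-2-(trimethylsilyl)ethyne
Product: 17 (R)-5-[2-(tert-butyldimethylsilyloxy)propyl]-3-(triisopropylsilyloxy)-2-(trimethylsilyl)phenol, via vinylketene 13 (not isolated), via 4-vinylcyclobutenone 14 (not isolated), via dienylketene 15 (not isolated), via cyclohexadienone 16 (not isolated)
Conditions: 12 (1.5 equiv), toluene (0.5 M), Ar, sealed tube, 80 °C then 110 °C
Reagents that add atoms: none
Why: Thermal 4π electrocyclic opening of 8 breaks its C(=O)–CH2 bond and gives vinylketene 13, whose carbonyl carbon is attacked by the silyl-bearing (nucleophilic) carbon of 12, so that the [2+2] cycloaddition gives 4-vinylcyclobutenone 14 with the new arene bonds C1–C2 and C3–C4. A second 4π opening of 14 gives dienylketene 15, thermal disrotatory 6π electrocyclisation closes the six-membered ring through C1–C6, and enolisation of dienone 16 gives phenol 17. This is the Danheiser benzannulation in its siloxyalkyne form, which is known to turn 3-alkylcyclobutenones into resorcinol monosilyl ethers. No stereocentre is created in 17 (the sp3 ring carbon of 14 is lost again on opening), and the carbinol carbon lies outside the reacting π system, so it should pass through the neutral thermolysis unchanged. The selectivity needed is the orientation of the ketene–alkyne cycloaddition: oxygen donation polarises 12, and the positive charge building on the oxygen-bearing carbon is β to the C–Si bond, so both substituents direct the same way and put O on C3, Si on C2 and the chain on C5. The trimethylsilyl group also makes the ynol silyl ether isolable (the hydrogen-terminated parent drifts to a silylketene) and shields the new phenol from acylation by 13.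

**Step 7**
Reactants: 17 (R)-5-[2-(tert-butyldimethylsilyloxy)propyl]-3-(triisopropylsilyloxy)-2-(trimethylsilyl)phenol
Product: 18 (R)-3-(2-hydroxypropyl)-5-(triisopropylsilyloxy)phenol
Conditions: HCl (1.25 M in MeOH), 0 °C → rt
Reagents that add atoms: none
Why: Acid-catalysed methanolysis cleaves the secondary alkyl TBS ether and ipso-protodesilylation (electrophilic substitution at a crowded carbon ortho to two oxygens and para to the chain) clears C2, whereas the aryl TIPS ether solvolyses far more slowly in acid and any loss of it does no harm to step 8.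

**Step 8**
Reactants: 18 (R)-3-(2-hydroxypropyl)-5-(triisopropylsilyloxy)phenol
Product: 19 (R)-1-[3,5-bis(benzyloxy)phenyl]propan-2-ol
Conditions: BnBr, CsF, K2CO3, DMF, rt
Reagents that add atoms: benzyl bromide, BrCc1ccccc1
Why: In this Williamson etherification carbonate ionises the free phenol and fluoride unmasks the aryl silyl ether as a second phenoxide, both are benzylated in the flask, and the far less acidic secondary alcohol stays free.

**Step 9**
Reactants: 20 methyl 2,4-dihydroxy-6-methylbenzoate (methyl orsellinate)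
Product: 21 methyl 2,4-bis(benzyloxy)-6-methylbenzoate
Conditions: BnBr, K2CO3, DMF, 60 °C
Reagents that add atoms: benzyl bromide, BrCc1ccccc1
Why: Williamson etherification benzylates both phenols, the hydrogen-bonded ortho one included once the mixture is warmed in DMF.

**Step 10**
Reactants: 21 methyl 2,4-bis(benzyloxy)-6-methylbenzoate
Product: 22 2,4-bis(benzyloxy)-6-methylbenzoic acid
Conditions: KOH, DMSO–H2O, 100 °C; then aq. HCl
Reagents that add atoms: potassium hydroxide, [K+].[OH-]
Why: Saponification of the doubly ortho-substituted and therefore slow methyl ester needs hot concentrated hydroxide, which aryl benzyl ethers tolerate.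

**Step 11**
Reactants: 22 2,4-bis(benzyloxy)-6-methylbenzoic acid; 23 tert-butyl (S)-3-hydroxybutanoate
Product: 24 tert-butyl (R)-3-{[2,4-bis(benzyloxy)-6-methylbenzoyl]oxy}butanoate
Conditions: PPh3, DIAD, toluene, 0 °C → rt
Reagents that add atoms: none
Why: The Mitsunobu esterification activates the alcohol and not the hindered carbonyl group, so the 2,6-disubstituted carboxylate only has to act as a nucleophile, and SN2 displacement of the oxyphosphonium group inverts (S)-23 to the R acyloxy centre of B1.

**Step 12**
Reactants: 24 tert-butyl (R)-3-{[2,4-bis(benzyloxy)-6-methylbenzoyl]oxy}butanoate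
Product: 25 (R)-3-{[2,4-bis(benzyloxy)-6-methylbenzoyl]oxy}butanoic acid
Conditions: TFA–CH2Cl2 (1:4), 0 °C → rt
Reagents that add atoms: none
Why: Acidolysis of the tert-butyl ester (loss of the tert-butyl cation as isobutene) leaves untouched the aryl ester and the benzyl ethers, which sit on an acyl-deactivated ring.

**Step 13**
Reactants: 25 (R)-3-{[2,4-bis(benzyloxy)-6-methylbenzoyl]oxy}butanoic acid; 19 (R)-1-[3,5-bis(benzyloxy)phenyl]propan-2-ol
Product: 26 (R)-1-[3,5-bis(benzyloxy)phenyl]propan-2-yl (R)-3-{[2,4-bis(benzyloxy)-6-methylbenzoyl]oxy}butanoate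
Conditions: DCC, DMAP (cat.), CH2Cl2, 0 °C → rt
Reagents that add atoms: none
Why: Steglich esterification of an unhindered aliphatic acid with a secondary alcohol keeps both stereocentres, catalytic DMAP at low temperature limits E1cB loss of the β-aroyloxy group, and the B1 acyl group doubles as the protecting group of the future ring C carbinol.

**Step 14**
Reactants: 26 (R)-1-[3,5-bis(benzyloxy)phenyl]propan-2-yl (R)-3-{[2,4-bis(benzyloxy)-6-methylbenzoyl]oxy}butanoate
Product: 28 (R)-1-[3,5-bis(benzyloxy)-2-formylphenyl]propan-2-yl (R)-3-{[2,4-bis(benzyloxy)-6-methylbenzoyl]oxy}butanoate, via iminium salt 27 (not isolated)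
Conditions: POCl3 (1.3 equiv), DMF, 0 °C → rt; then aq. NaOAc
Reagents that add atoms: N,N-dimethylformamide, CN(C)C=O; water, O
Why: In the Vilsmeier–Haack formylation the weak chloroiminium electrophile prefers the acyl-free ring to ring A and, as with other 3,5-dialkoxyalkylbenzenes, attacks the position para to one benzyloxy group and ortho to the chain rather than the crowded site between the two benzyloxy groups.

**Step 15**
Reactants: 28 (R)-1-[3,5-bis(benzyloxy)-2-formylphenyl]propan-2-yl (R)-3-{[2,4-bis(benzyloxy)-6-methylbenzoyl]oxy}butanoate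
Product: 29 2,4-bis(benzyloxy)-6-{(R)-2-[((R)-3-{[2,4-bis(benzyloxy)-6-methylbenzoyl]oxy}butanoyl)oxy]propyl}benzoic acid
Conditions: NaClO2, NaH2PO4, 2-methylbut-2-ene, t-BuOH–THF–H2O, rt
Reagents that add atoms: sodium chlorite, [Na+].[O-]Cl=O
Why: The Pinnick oxidation converts the aryl aldehyde to the acid in a buffered medium that the esters tolerate, and 2-methylbut-2-ene traps HOCl before it can chlorinate the electron-rich rings.

**Step 16**
Reactants: 29 A–B1–C acid (name as in step 15); 23 tert-butyl (S)-3-hydroxybutanoate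
Product: 30 tert-butyl (R)-3-[(2,4-bis(benzyloxy)-6-{(R)-2-[((R)-3-{[2,4-bis(benzyloxy)-6-methylbenzoyl]oxy}butanoyl)oxy]propyl}benzoyl)oxy]butanoate
Conditions: PPh3, DIAD, 23 (excess), toluene, 0 °C → rt
Reagents that add atoms: none
Why: This second Mitsunobu esterification again spares the crowded aroyl carbon from attack, uses the cheap alcohol in excess, and sets the R centre of B2 by SN2 inversion of (S)-23.

**Step 17**
Reactants: 30 A–B1–C–B2 tert-butyl ester (name as in step 16)
Product: 31 (R)-3-[(2,4-bis(benzyloxy)-6-{(R)-2-[((R)-3-{[2,4-bis(benzyloxy)-6-methylbenzoyl]oxy}butanoyl)oxy]propyl}benzoyl)oxy]butanoic acid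
Conditions: TFA–CH2Cl2 (1:4), 0 °C → rt
Reagents that add atoms: none
Why: Acidolysis of the tert-butyl ester is run before the acid-sensitive, acyl-free ring D is attached, so all four benzyl ethers present sit on deactivated rings and should survive.

**Step 18**
Reactants: 31 A–B1–C–B2 acid (name as in step 17); 19 (R)-1-[3,5-bis(benzyloxy)phenyl]propan-2-ol
Product: 32 hexa-O-benzyl Hansforester A (all six phenols as benzyl ethers and all four centres R)
Conditions: DCC, DMAP (cat.), CH2Cl2, 0 °C → rt
Reagents that add atoms: none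
Why: This Steglich esterification is of the same type as step 13 and joins an unhindered aliphatic acid to the secondary alcohol with retention at every stereocentre.

**Step 19**
Reactants: 32 hexa-O-benzyl Hansforester A
Product: 33 Hansforester A
Conditions: H2 (1 atm), 10% Pd/C, EtOAc–THF, rt
Reagents that add atoms: none
Why: Catalytic hydrogenolysis cleaves the six benzylic C–O bonds under neutral conditions, whereas the four esters (whose alkyl C–O bonds are not benzylic) and the four stereocentres are unaffected.

**Compound list**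

1 | (R)-propylene oxide | C[C@@H]1CO1 | starting material
2 | lithium acetylide–ethylenediamine complex | [Li+].[C-]#C.NCCN | starting material
3 | (R)-pent-4-yn-2-ol | C[C@H](CC#C)O | intermediate
4 | (R)-tert-butyldimethyl(pent-4-yn-2-yloxy)silane | C[C@H](CC#C)O[Si](C)(C)C(C)(C)C | intermediate
5 | trichloroacetyl chloride | ClC(=O)C(Cl)(Cl)Cl | starting material
6 | dichloroketene (not isolated) | ClC(Cl)=C=O | intermediate
7 | (R)-3-[2-(tert-butyldimethylsilyloxy)propyl]-4,4-dichlorocyclobut-2-en-1-one | C[C@H](CC1=CC(=O)C1(Cl)Cl)O[Si](C)(C)C(C)(C)C | intermediate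
8 | (R)-3-[2-(tert-butyldimethylsilyloxy)propyl]cyclobut-2-en-1-one | C[C@H](CC1=CC(=O)C1)O[Si](C)(C)C(C)(C)C | intermediate
9 | ethynyltrimethylsilane | C#C[Si](C)(C)C | starting material
10 | lithium (trimethylsilyl)acetylide (not isolated) | [Li+].[C-]#C[Si](C)(C)C | intermediate
11 | lithium 2-(trimethylsilyl)ethynolate (not isolated) | [Li+].[O-]C#C[Si](C)(C)C | intermediate
12 | 1-(triisopropylsilyloxy)-2-(trimethylsilyl)ethyne | C[Si](C)(C)C#CO[Si](C(C)C)(C(C)C)C(C)C | intermediate
13 | (R)-5-(tert-butyldimethylsilyloxy)-3-methylidenehex-1-en-1-one, vinylketene (not isolated) | C[C@H](CC(=C)C=C=O)O[Si](C)(C)C(C)(C)C | intermediate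
14 | 4-[(R)-4-(tert-butyldimethylsilyloxy)pent-1-en-2-yl]-3-(triisopropylsilyloxy)-2-(trimethylsilyl)cyclobut-2-en-1-one, ring C4 epimers (not isolated) | C[C@H](CC(=C)C1C(=O)C([Si](C)(C)C)=C1O[Si](C(C)C)(C(C)C)C(C)C)O[Si](C)(C)C(C)(C)C | intermediate
15 | (R,3E)-7-(tert-butyldimethylsilyloxy)-5-methylidene-3-(triisopropylsilyloxy)-2-(trimethylsilyl)octa-1,3-dien-1-one, dienylketene (not isolated) | C[C@H](CC(=C)/C=C(/O[Si](C(C)C)(C(C)C)C(C)C)C(=C=O)[Si](C)(C)C)O[Si](C)(C)C(C)(C)C | intermediate
16 | 5-[(R)-2-(tert-butyldimethylsilyloxy)propyl]-3-(triisopropylsilyloxy)-2-(trimethylsilyl)cyclohexa-2,4-dien-1-one (not isolated) | C[C@H](CC1=CC(O[Si](C(C)C)(C(C)C)C(C)C)=C([Si](C)(C)C)C(=O)C1)O[Si](C)(C)C(C)(C)C | intermediate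
17 | (R)-5-[2-(tert-butyldimethylsilyloxy)propyl]-3-(triisopropylsilyloxy)-2-(trimethylsilyl)phenol | C[C@H](Cc1cc(O)c([Si](C)(C)C)c(O[Si](C(C)C)(C(C)C)C(C)C)c1)O[Si](C)(C)C(C)(C)C | intermediate
18 | (R)-3-(2-hydroxypropyl)-5-(triisopropylsilyloxy)phenol | C[C@H](Cc1cc(O)cc(O[Si](C(C)C)(C(C)C)C(C)C)c1)O | intermediate
19 | (R)-1-[3,5-bis(benzyloxy)phenyl]propan-2-ol | C[C@H](Cc1cc(OCc2ccccc2)cc(OCc2ccccc2)c1)O | intermediate
20 | methyl 2,4-dihydroxy-6-methylbenzoate | COC(=O)c1c(C)cc(O)cc1O | starting material
21 | methyl 2,4-bis(benzyloxy)-6-methylbenzoate | COC(=O)c1c(C)cc(OCc2ccccc2)cc1OCc1ccccc1 | intermediate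
22 | 2,4-bis(benzyloxy)-6-methylbenzoic acid | Cc1cc(OCc2ccccc2)cc(OCc2ccccc2)c1C(=O)O | intermediate
23 | tert-butyl (S)-3-hydroxybutanoate | C[C@H](O)CC(=O)OC(C)(C)C | starting material
24 | tert-butyl (R)-3-{[2,4-bis(benzyloxy)-6-methylbenzoyl]oxy}butanoate | Cc1cc(OCc2ccccc2)cc(OCc2ccccc2)c1C(=O)O[C@H](C)CC(=O)OC(C)(C)C | intermediate
25 | (R)-3-{[2,4-bis(benzyloxy)-6-methylbenzoyl]oxy}butanoic acid | Cc1cc(OCc2ccccc2)cc(OCc2ccccc2)c1C(=O)O[C@H](C)CC(=O)O | intermediate
26 | (R)-1-[3,5-bis(benzyloxy)phenyl]propan-2-yl (R)-3-{[2,4-bis(benzyloxy)-6-methylbenzoyl]oxy}butanoate | Cc1cc(OCc2ccccc2)cc(OCc2ccccc2)c1C(=O)O[C@H](C)CC(=O)O[C@H](C)Cc1cc(OCc2ccccc2)cc(OCc2ccccc2)c1 | intermediate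
27 | aryl(dimethyl)iminium chloride of 28 (not isolated) | Cc1cc(OCc2ccccc2)cc(OCc2ccccc2)c1C(=O)O[C@H](C)CC(=O)O[C@H](C)Cc1cc(OCc2ccccc2)cc(OCc2ccccc2)c1C=[N+](C)C.[Cl-] | intermediate
28 | (R)-1-[3,5-bis(benzyloxy)-2-formylphenyl]propan-2-yl (R)-3-{[2,4-bis(benzyloxy)-6-methylbenzoyl]oxy}butanoate | Cc1cc(OCc2ccccc2)cc(OCc2ccccc2)c1C(=O)O[C@H](C)CC(=O)O[C@H](C)Cc1cc(OCc2ccccc2)cc(OCc2ccccc2)c1C=O | intermediate
29 | A–B1–C acid: 2,4-bis(benzyloxy)-6-{(R)-2-[((R)-3-{[2,4-bis(benzyloxy)-6-methylbenzoyl]oxy}butanoyl)oxy]propyl}benzoic acid | Cc1cc(OCc2ccccc2)cc(OCc2ccccc2)c1C(=O)O[C@H](C)CC(=O)O[C@H](C)Cc1cc(OCc2ccccc2)cc(OCc2ccccc2)c1C(=O)O | intermediate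
30 | A–B1–C–B2 tert-butyl ester (all R) | Cc1cc(OCc2ccccc2)cc(OCc2ccccc2)c1C(=O)O[C@H](C)CC(=O)O[C@H](C)Cc1cc(OCc2ccccc2)cc(OCc2ccccc2)c1C(=O)O[C@H](C)CC(=O)OC(C)(C)C | intermediate
31 | A–B1–C–B2 acid (all R) | Cc1cc(OCc2ccccc2)cc(OCc2ccccc2)c1C(=O)O[C@H](C)CC(=O)O[C@H](C)Cc1cc(OCc2ccccc2)cc(OCc2ccccc2)c1C(=O)O[C@H](C)CC(=O)O | intermediate
32 | hexa-O-benzyl Hansforester A | Cc1cc(OCc2ccccc2)cc(OCc2ccccc2)c1C(=O)O[C@H](C)CC(=O)O[C@H](C)Cc1cc(OCc2ccccc2)cc(OCc2ccccc2)c1C(=O)O[C@H](C)CC(=O)O[C@H](C)Cc1cc(OCc2ccccc2)cc(OCc2ccccc2)c1 | intermediate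
33 | Hansforester A | Cc1cc(O)cc(O)c1C(=O)O[C@H](C)CC(=O)O[C@H](C)Cc1cc(O)cc(O)c1C(=O)O[C@H](C)CC(=O)O[C@H](C)Cc1cc(O)cc(O)c1 | target

**Step count.** The route has 19 steps in total. The longest linear sequence is 14 steps (1–4, 6–8, 13–19). The side branches are step 5 (one step from 9) and steps 9–12 (four steps from 20).

**Steps most likely to fail**

1. **Step 6.** The bulky C-silyl terminus may slow capture of the vinylketene. Ketene dimerisation, acylation of the product phenol or O-to-C silyl drift in the alkyne could then take over, or the cascade could stall at the four-membered adduct. The fallback sets out from 1 and comes back at 19. Commercial 1,3-bis(benzyloxy)-5-bromobenzene is turned with Mg turnings in THF into 3,5-bis(benzyloxy)phenylmagnesium bromide F1. This opens epoxide 1 at its CH2 carbon under CuI catalysis (THF, −30 → 0 °C) and should give 19 directly with the R centre intact. The ring is then bought rather than built, and steps 2–8 fall away.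

2. **Step 5.** Peroxide or tert-butoxide may attack silicon with loss of the C-silyl group, oxygen transfer may stay incomplete, or silylation may occur at carbon to give a ketene. The fallback replaces 9 and 10 and comes back at ynolate 11. Commercial (trimethylsilyl)diazomethane is lithiated with n-BuLi (THF, −78 °C) to lithio(trimethylsilyl)diazomethane F2. This takes up CO (1 atm) and loses N2 to give the same ynolate 11, which is silylated in the flask with TIPSOTf to 12. Carbonylation takes the place of oxidation, so no peroxide or alkoxide meets the C–Si bond.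

3. **Step 16.** β-Elimination of the activated alcohol to the crotonate may outrun displacement by the crowded carboxylate of the large acid. The fallback sets out from 29 and comes back at 30. Acid 29 is converted with oxalyl chloride and catalytic DMF (CH2Cl2, 0 °C) into the A–B1–C acid chloride F3. This acylates commercial tert-butyl (R)-3-hydroxybutanoate (C[C@@H](O)CC(=O)OC(C)(C)C; Et3N, DMAP, CH2Cl2, 0 °C → rt) with retention. Acyl activation replaces alcohol activation, so no leaving group stands β to the ester carbonyl before the bond is made.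

**Further compounds**

F1 | step 6 | 3,5-bis(benzyloxy)phenylmagnesium bromide | Br[Mg]c1cc(OCc2ccccc2)cc(OCc2ccccc2)c1
F2 | step 5 | lithio(trimethylsilyl)diazomethane | [Li]C(=[N+]=[N-])[Si](C)(C)C
F3 | step 16 | A–B1–C acid chloride (acid chloride of 29) | Cc1cc(OCc2ccccc2)cc(OCc2ccccc2)c1C(=O)O[C@H](C)CC(=O)O[C@H](C)Cc1cc(OCc2ccccc2)cc(OCc2ccccc2)c1C(Cl)=O
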